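**Strategy.** The route rests on cutting the C5–C11 bond, which is shared by the cyclobutane (C4–C5–C11–C10) and the cyclohexanone ring C1–C2–C3–C4–C5–C11. The precursor is a hydrobenzo[7]annulenone: the enone C1(=O)–C11=C10 fused at C4–C10 to the fully oxygenated seven-membered ring, with a tosylate at C5. It is built from cyclohexadiene by asymmetric cycloalkenylboration, an acyl-anion conjugate addition and an aldol ring closure. In the key step Me2CuLi adds to C10; the regiospecific C1/C11 enolate, held 1,3 to C5 across the new quaternary C10, displaces the tosylate. One operation sets C10 and C11 and closes the four- and six-membered rings. A late cuprate addition installs C3–Me.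

Key step: step 9

Remark: both esters are taken as angelates (Z) as drawn. Locants follow the longipinane skeleton (C1 ketone, C3 methyl-bearing carbon, C4/C5/C11/C10 cyclobutane, C6 gem-dimethyl, C7 and C9 ester carbons). Aldehyde 3 is made, not bought.

Step 1
Reactants: 1 2-methyl-1-(trimethylsilyloxy)prop-1-ene; 2 trimethyl orthoformate
Product: 3 3,3-dimethoxy-2,2-dimethylpropanal
Conditions: TMSOTf (5 mol%), CH2Cl2, −78 °C
Reagents that add atoms: none
Why: Noyori-type Mukaiyama addition of the enol silane to the TMSOTf-generated dimethoxycarbenium ion; the aldehyde formed has a quaternary α-carbon and cannot enolise.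

Step 2
Reactants: 4 cyclohexa-1,3-diene; 3 3,3-dimethoxy-2,2-dimethylpropanal
Product: 6 (1S)-1-[(1R)-cyclohex-2-en-1-yl]-3,3-dimethoxy-2,2-dimethylpropan-1-ol (syn), via cyclohexenylborane 5 (not isolated)
Conditions: (−)-Ipc2BH (from (+)-α-pinene), THF, −25 °C; then 3, −78 °C → rt; NaOH, H2O2
Reagents that add atoms: none
Why: Brown asymmetric cycloalkenylboration: hydroboration should give the (S)-allylborane, which adds to 3 through a chair Zimmerman–Traxler transition state (suprafacial SE2′, ring CH2 as the Z substituent) to give the syn adduct, setting C5 (S) and C4 (R).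

Step 3
Reactants: 6 (1S)-1-[(1R)-cyclohex-2-en-1-yl]-3,3-dimethoxy-2,2-dimethylpropan-1-ol
Product: 7 (1S)-1-[(1R)-cyclohex-2-en-1-yl]-3,3-dimethoxy-2,2-dimethylpropyl 4-methylbenzenesulfonate
Conditions: TsCl, Et3N, Me3N·HCl (cat.), CH2Cl2, 0 °C → rt
Reagents that add atoms: 4-methylbenzenesulfonyl chloride, Cc1ccc(cc1)S(Cl)(=O)=O
Why: Sulfonylation of the hindered secondary alcohol (Tanabe conditions) proceeds with retention at C5 and installs the nucleofuge while C5 is still remote from any carbonyl group.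

Step 4
Reactants: 7 (1S)-1-[(1R)-cyclohex-2-en-1-yl]-3,3-dimethoxy-2,2-dimethylpropyl 4-methylbenzenesulfonate
Product: 8 (1S)-3,3-dimethoxy-2,2-dimethyl-1-[(1R)-4-oxocyclohex-2-en-1-yl]propyl 4-methylbenzenesulfonate
Conditions: Rh2(cap)4 (1 mol%), t-BuOOH, K2CO3, CH2Cl2, rt
Reagents that add atoms: tert-butyl hydroperoxide, CC(C)(C)OO
Why: Rh2(cap)4-catalysed allylic oxidation should attack the unhindered allylic CH2 (C1) rather than the substituted C4–H, giving the 4-substituted cyclohex-2-enone without touching C4 or C5.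

Step 5
Reactants: 8 (1S)-3,3-dimethoxy-2,2-dimethyl-1-[(1R)-4-oxocyclohex-2-en-1-yl]propyl 4-methylbenzenesulfonate; 9 ethyl vinyl ether
Product: 11 (1S)-1-[(1R)-2-(1-ethoxyvinyl)-4-oxocyclohex-2-en-1-yl]-3,3-dimethoxy-2,2-dimethylpropyl 4-methylbenzenesulfonate, via silyl enol ether 10 (not isolated)
Conditions: (1-ethoxyvinyl)2CuLi (from 9, t-BuLi, CuI), TMSCl, THF, −78 °C; then Pd(OAc)2, MeCN, rt
Reagents that add atoms: none
Why: TMSCl-accelerated conjugate addition of the acyl-anion equivalent bis(1-ethoxyvinyl)cuprate (anti to the C4 side chain) gives a regiodefined silyl enol ether, and Saegusa–Ito oxidation restores the enone with C9 now on C10, erasing the transient C10 stereocentre.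

Step 6
Reactants: 11 (1S)-1-[(1R)-2-(1-ethoxyvinyl)-4-oxocyclohex-2-en-1-yl]-3,3-dimethoxy-2,2-dimethylpropyl 4-methylbenzenesulfonate
Product: 13 (4aR,5S,7R)-7-hydroxy-6,6-dimethyl-2,9-dioxo-3,4,4a,5,6,7,8,9-octahydro-2H-benzo[7]annulen-5-yl 4-methylbenzenesulfonate (4a-H/5-OTs/7-OH all cis), via keto aldehyde 12 (not isolated)
Conditions: 1 M HCl, THF, rt → 40 °C
Reagents that add atoms: water, O
Why: Acid hydrolysis unmasks the C9 methyl ketone and the C7 aldehyde, and the reversible acid-catalysed intramolecular aldol addition (7-enolexo, C8 onto C7) is expected to settle on the isomer with C7–OH cis to C5–OTs (both pseudo-equatorial flanking C6), the non-basic medium sparing the C4–H/C5–OTs array.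

Step 7
Reactants: 13 (4aR,5S,7R)-7-hydroxy-6,6-dimethyl-2,9-dioxo-3,4,4a,5,6,7,8,9-octahydro-2H-benzo[7]annulen-5-yl 4-methylbenzenesulfonate
Product: 14 (4aR,5S,7R,9R)-7,9-dihydroxy-6,6-dimethyl-2-oxo-3,4,4a,5,6,7,8,9-octahydro-2H-benzo[7]annulen-5-yl 4-methylbenzenesulfonate (9-OH trans to 7-OH)
Conditions: Me4NBH(OAc)3, MeCN/AcOH, −30 °C
Reagents that add atoms: none
Why: Evans–Saksena reduction: intramolecular hydride delivery from the C7-O-bound acetoxyborohydride should give the 1,3-anti diol (C9–OH trans to C7–OH) and leave the C1 enone untouched.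

Step 8
Reactants: 14 (4aR,5S,7R,9R)-7,9-dihydroxy-6,6-dimethyl-2-oxo-3,4,4a,5,6,7,8,9-octahydro-2H-benzo[7]annulen-5-yl 4-methylbenzenesulfonate
Product: 15 (4aR,5S,7R,9R)-6,6-dimethyl-2-oxo-7,9-bis(triethylsilyloxy)-3,4,4a,5,6,7,8,9-octahydro-2H-benzo[7]annulen-5-yl 4-methylbenzenesulfonate
Conditions: Et3SiOTf (2.5 equiv), 2,6-lutidine, CH2Cl2, −78 °C
Reagents that add atoms: triethylsilyl trifluoromethanesulfonate (two equivalents, one per hydroxyl), CC[Si](CC)(CC)OS(=O)(=O)C(F)(F)F
Why: Silylation with the silyl triflate and a hindered weak base protects both hydroxyls before a C9 alkoxide can displace the C5 tosylate, and leaves a bulky C9–OSiEt3 group to steer the cuprate.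

Step 9
Reactants: 15 (4aR,5S,7R,9R)-6,6-dimethyl-2-oxo-7,9-bis(triethylsilyloxy)-3,4,4a,5,6,7,8,9-octahydro-2H-benzo[7]annulen-5-yl 4-methylbenzenesulfonate
Product: 17 7,9-bis(triethylsilyloxy)-12-norlongipinan-1-one (tricyclic ketone without the C3 methyl), via lithium enolate 16 (not isolated)
Conditions: Me2CuLi, Et2O, −40 → 0 °C; then HMPA, THF, 0 → 50 °C
Reagents that add atoms: lithium dimethylcuprate, [Li+].C[Cu-]C
Why: Conjugate addition–cycloalkylation (Michael-initiated ring closure): Me2CuLi adds to the enone β-carbon C10 and the regiospecifically formed C1–O/C11 enolate attacks C5 in an intramolecular SN2 displacement of tosylate. The closest known reactions are cuprate angular methylation of Δ1(9)-octal-2-ones and the keto-tosylate cycloalkylations that close the cyclobutane of pinane- and copaene-type skeletons. The C11–C5 bond closes the cyclobutane C4–C5–C11–C10 in a 4-exo-tet mode and, by the same bond, completes the six-membered ring C1–C2–C3–C4–C5–C11, the last ring of the skeleton. C10 is set by methyl delivery anti to the C9–OSiEt3 group and anti to the C4–C5 bond (axial attack, cis ring fusion); C11 is then fixed by the bridge and C5 is inverted. O-alkylation would need a bridgehead enol ether and is excluded, and E2 loss of TsOH is disfavoured because C6 is quaternary and C4–H is syn to the tosylate. The step exploits the 1,3-relation of C11 (α to the C1 ketone) and C5 across C10.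

Step 10
Reactants: 17 7,9-bis(triethylsilyloxy)-12-norlongipinan-1-one
Product: 19 7,9-bis(triethylsilyloxy)-12-norlongipin-2-en-1-one, via silyl enol ether 18 (not isolated)
Conditions: LDA, TMSCl, THF, −78 °C; then Pd(OAc)2, MeCN, rt
Reagents that add atoms: none
Why: Saegusa–Ito dehydrogenation: the C1 ketone can enolise only toward C2 (C11 is a bridgehead of the bicyclo[3.1.1]heptanone), so the C2=C3 enone should form regiospecifically.

Step 11
Reactants: 19 7,9-bis(triethylsilyloxy)-12-norlongipin-2-en-1-one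
Product: 20 7,9-bis(triethylsilyloxy)longipinan-1-one (C3 methyl anti to the C10 methyl)
Conditions: Me2CuLi, Et2O, −78 → −20 °C; aq. NH4Cl
Reagents that add atoms: lithium dimethylcuprate, [Li+].C[Cu-]C
Why: Cuprate conjugate addition to the apoverbenone-like enone should occur on the face flanked by C5–H and away from the C10 methyl, setting C3 as in the target.

Step 12
Reactants: 20 7,9-bis(triethylsilyloxy)longipinan-1-one
Product: 21 7,9-dihydroxylongipinan-1-one
Conditions: HF·pyridine, THF, 0 °C → rt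
Reagents that add atoms: none
Why: Fluoride-mediated desilylation under mildly acidic conditions frees both secondary hydroxyls without enolising the ketone.

Step 13
Reactants: 21 7,9-dihydroxylongipinan-1-one; 22 angelic acid (2 equivalents consumed, one per hydroxyl)
Product: 23 7,9-di-O-angeloyl-longipinan-1-one (target)
Conditions: 22 (excess), 2,4,6-Cl3C6H2COCl, Et3N, toluene, rt; then 21, toluene, 80 °C (no DMAP)
Reagents that add atoms: angelic acid (the second equivalent of 22, which forms the second ester), C/C=C(/C)C(=O)O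
Why: Yamaguchi-type esterification with the preformed mixed anhydride of angelic acid, run without DMAP to avoid Z→E isomerisation, should acylate both hindered secondary hydroxyls, each taking one angeloyl group.

**Compound list**

1 | 2-methyl-1-(trimethylsilyloxy)prop-1-ene | CC(C)=CO[Si](C)(C)C | starting material
2 | trimethyl orthoformate | COC(OC)OC | starting material
3 | 3,3-dimethoxy-2,2-dimethylpropanal | COC(OC)C(C)(C)C=O | intermediate
4 | cyclohexa-1,3-diene | C1=CC=CCC1 | starting material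
5 | [(1S)-cyclohex-2-en-1-yl]bis(isopinocampheyl)borane (Ipc from (+)-α-pinene; not isolated) | B([C@@H]1C=CCCC1)([C@@H]1C[C@@H]2C[C@H]([C@H]1C)C2(C)C)[C@@H]1C[C@@H]2C[C@H]([C@H]1C)C2(C)C | intermediate
6 | (1S)-1-[(1R)-cyclohex-2-en-1-yl]-3,3-dimethoxy-2,2-dimethylpropan-1-ol | COC(OC)C(C)(C)[C@@H](O)[C@H]1C=CCCC1 | intermediate
7 | (1S)-1-[(1R)-cyclohex-2-en-1-yl]-3,3-dimethoxy-2,2-dimethylpropyl 4-methylbenzenesulfonate | COC(OC)C(C)(C)[C@@H](OS(=O)(=O)c1ccc(C)cc1)[C@H]1C=CCCC1 | intermediate
8 | (1S)-3,3-dimethoxy-2,2-dimethyl-1-[(1R)-4-oxocyclohex-2-en-1-yl]propyl 4-methylbenzenesulfonate | COC(OC)C(C)(C)[C@@H](OS(=O)(=O)c1ccc(C)cc1)[C@H]1C=CC(=O)CC1 | intermediate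
9 | ethyl vinyl ether | C=COCC | starting material
10 | trimethylsilyl enol ether of the conjugate adduct (1-ethoxyvinyl at C10 trans to the C4 side chain; not isolated) | COC(OC)C(C)(C)[C@@H](OS(=O)(=O)c1ccc(C)cc1)[C@H]1[C@H](C(=C)OCC)C=C(O[Si](C)(C)C)CC1 | intermediate
11 | (1S)-1-[(1R)-2-(1-ethoxyvinyl)-4-oxocyclohex-2-en-1-yl]-3,3-dimethoxy-2,2-dimethylpropyl 4-methylbenzenesulfonate | COC(OC)C(C)(C)[C@@H](OS(=O)(=O)c1ccc(C)cc1)[C@H]1C(C(=C)OCC)=CC(=O)CC1 | intermediate
12 | (1S)-1-[(1R)-2-acetyl-4-oxocyclohex-2-en-1-yl]-2,2-dimethyl-3-oxopropyl 4-methylbenzenesulfonate (not isolated) | O=CC(C)(C)[C@@H](OS(=O)(=O)c1ccc(C)cc1)[C@H]1C(C(C)=O)=CC(=O)CC1 | intermediate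
13 | (4aR,5S,7R)-7-hydroxy-6,6-dimethyl-2,9-dioxo-3,4,4a,5,6,7,8,9-octahydro-2H-benzo[7]annulen-5-yl 4-methylbenzenesulfonate (4a-H/5-OTs/7-OH all cis) | O[C@@H]1CC(=O)C2=CC(=O)CC[C@H]2[C@H](OS(=O)(=O)c3ccc(C)cc3)C1(C)C | intermediate
14 | (4aR,5S,7R,9R)-7,9-dihydroxy-6,6-dimethyl-2-oxo-3,4,4a,5,6,7,8,9-octahydro-2H-benzo[7]annulen-5-yl 4-methylbenzenesulfonate (9-OH trans to 7-OH) | O[C@@H]1C[C@@H](O)C2=CC(=O)CC[C@H]2[C@H](OS(=O)(=O)c3ccc(C)cc3)C1(C)C | intermediate
15 | 7,9-bis(triethylsilyl) ether of 14 | CC[Si](CC)(CC)O[C@@H]1C[C@@H](O[Si](CC)(CC)CC)C2=CC(=O)CC[C@H]2[C@H](OS(=O)(=O)c3ccc(C)cc3)C1(C)C | intermediate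
16 | lithium C1/C11 enolate of the cis-fused C10-methyl conjugate adduct (not isolated) | CC[Si](CC)(CC)O[C@@H]1C[C@@H](O[Si](CC)(CC)CC)[C@@]2(C)C=C([O-])CC[C@H]2[C@H](OS(=O)(=O)c3ccc(C)cc3)C1(C)C.[Li+] | intermediate
17 | 7,9-bis(triethylsilyloxy)-12-norlongipinan-1-one | CC[Si](CC)(CC)O[C@@H]1C[C@@H](O[Si](CC)(CC)CC)[C@]2(C)[C@@H]3[C@@H]([C@H]2C(=O)CC3)C1(C)C | intermediate
18 | C1 trimethylsilyl enol ether (C1=C2) of 17 (not isolated) | CC[Si](CC)(CC)O[C@@H]1C[C@@H](O[Si](CC)(CC)CC)[C@]2(C)[C@@H]3[C@@H]([C@H]2C(O[Si](C)(C)C)=CC3)C1(C)C | intermediate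
19 | 7,9-bis(triethylsilyloxy)-12-norlongipin-2-en-1-one | CC[Si](CC)(CC)O[C@@H]1C[C@@H](O[Si](CC)(CC)CC)[C@]2(C)[C@@H]3[C@@H]([C@H]2C(=O)C=C3)C1(C)C | intermediate
20 | 7,9-bis(triethylsilyloxy)longipinan-1-one | CC[Si](CC)(CC)O[C@@H]1C[C@@H](O[Si](CC)(CC)CC)[C@]2(C)[C@@H]3[C@@H]([C@H]2C(=O)C[C@H]3C)C1(C)C | intermediate
21 | 7,9-dihydroxylongipinan-1-one | O[C@@H]1C[C@@H](O)[C@]2(C)[C@@H]3[C@@H]([C@H]2C(=O)C[C@H]3C)C1(C)C | intermediate
22 | angelic acid, (Z)-2-methylbut-2-enoic acid | C/C=C(/C)C(=O)O | starting material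
23 | 7,9-di-O-angeloyl-longipinan-1-one | C/C=C(/C)C(=O)O[C@@H]1C[C@@H](OC(=O)/C(C)=C\C)[C@]2(C)[C@@H]3[C@@H]([C@H]2C(=O)C[C@H]3C)C1(C)C | target

**Totals.** 13 steps; longest linear sequence 13 steps.

**Steps most likely to fail, with fallbacks**

Step 9 (key step). The conjugate addition at the congested C10 may be slow, and the copper/lithium enolate may be protonated or decompose before it displaces the neopentyl-type C5 tosylate. Fallback (stepwise enol-silane route): 15 is treated with Me2CuLi/TMSCl (Corey–Boaz conditions) and the trimethylsilyl enol ether of the C10-methyl adduct F1 is isolated. Anhydrous fluoride (Bu4N Ph3SiF2, THF/DMSO, 60 °C) then generates a naked ammonium enolate that should cyclise; the sequence returns to the route at 17.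

Step 6. The β-hydroxy ketone may dehydrate under acid, the seven-membered aldol closure may be slow, or attack on the C7 aldehyde may show poor facial selectivity. Fallback (kinetic Mukaiyama closure): keto aldehyde 12 is isolated after brief hydrolysis of 11 and treated with TMSOTf/i-Pr2NEt in CH2Cl2 at −78 °C. This forms the methyl-ketone enol silane in the flask and adds it to the silyl-activated aldehyde, giving the C7 trimethylsilyl ether of the aldol F2; mild aqueous acid returns to the route at 13.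

Step 13. Acylation of the two hindered hydroxyls may stall, or the angelate may isomerise to the tiglate during the slow acylation. Fallback (build the Z-alkene after acylation): 21 is esterified with the saturated acid 2-[bis(2,2,2-trifluoroethoxy)phosphoryl]propanoic acid (DCC, DMAP) to give the bis(phosphonopropionate) F3. Double Still–Gennari olefination with acetaldehyde (KHMDS, 18-crown-6, THF, −78 °C) then forms both (Z)-2-methylbut-2-enoates and returns to the route at 23.

Further compounds

F1 | step 9 | trimethylsilyl enol ether of the cis-fused C10-methyl conjugate adduct of 15 | CC[Si](CC)(CC)O[C@@H]1C[C@@H](O[Si](CC)(CC)CC)[C@@]2(C)C=C(O[Si](C)(C)C)CC[C@H]2[C@H](OS(=O)(=O)c3ccc(C)cc3)C1(C)C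
F2 | step 6 | C7 trimethylsilyl ether of aldol 13 | C[Si](C)(C)O[C@@H]1CC(=O)C2=CC(=O)CC[C@H]2[C@H](OS(=O)(=O)c3ccc(C)cc3)C1(C)C
F3 | step 13 | 7,9-bis{2-[bis(2,2,2-trifluoroethoxy)phosphoryl]propanoate} of 21 (mixture at the phosphonate α-carbons) | CC(P(=O)(OCC(F)(F)F)OCC(F)(F)F)C(=O)O[C@@H]1C[C@@H](OC(=O)C(C)P(=O)(OCC(F)(F)F)OCC(F)(F)F)[C@]2(C)[C@@H]3[C@@H]([C@H]2C(=O)C[C@H]3C)C1(C)C
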